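The pyran ring (ring C) of the target carries O1 on C2 and the ester oxygen on C3 on neighbouring carbons, so the chroman is the six-membered isomer of an oxiranium ion that can be reached from a 2-(α-sulfonyloxybenzyl)-2,3-dihydrobenzofuran. In one operation the key step forms the O1–C2 bond and the C3–O ester bond, enlarges the furan to the pyran and sets C2 and C3 (2,3-cis) by double inversion. Its precursor is the threo (S,S) benzylic mesylate of a 4,6-bis(benzyloxy)dihydrobenzofuran bearing an electron-poor 3,4-bis(benzyloxycarbonyloxy)phenyl group, made from a cis-1,3-diarylpropene by Jacobsen epoxidation and 5-exo phenoxide opening. All protecting groups fall in one final hydrogenolysis.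

Key step: step 13

Assumption: the (S,S)-Mn(salen) catalyst is taken to show the same sense of induction on alkene 10 as on cis-β-methylstyrene and indene (S-configured benzylic carbon); if the sense were opposite, the (R,R)-catalyst would be used.

**Step 1**
Reactants: 1 2,4,6-trihydroxybenzaldehyde
Product: 2 2,4-bis(benzyloxy)-6-hydroxybenzaldehyde
Conditions: BnBr (2.05 equiv), K2CO3 (2.1 equiv), DMF, 0 °C to rt
Reagents that add atoms: benzyl bromide, BrCc1ccccc1
Why: Williamson etherification that should take the para and one ortho hydroxyl and spare the second ortho hydroxyl, whose hydrogen bond to the formyl oxygen lowers its nucleophilicity.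

**Step 2**
Reactants: 2 2,4-bis(benzyloxy)-6-hydroxybenzaldehyde
Product: 3 2,4-bis(benzyloxy)-6-(triisopropylsilyloxy)benzaldehyde
Conditions: TIPSOTf, 2,6-lutidine, CH2Cl2, 0 °C
Reagents that add atoms: triisopropylsilyl trifluoromethanesulfonate, CC(C)[Si](OS(=O)(=O)C(F)(F)F)(C(C)C)C(C)C
Why: Silylation of the phenol, giving a bulky silyl ether that should resist O-to-O migration in step 5, survive the acid of step 6 and be the only group cleaved by fluoride in step 9.

**Step 3**
Reactants: 4 3,4-dihydroxybenzaldehyde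
Product: 5 3,4-bis(allyloxy)benzaldehyde
Conditions: allyl bromide (2.4 equiv), K2CO3, DMF, rt, under N2
Reagents that add atoms: allyl bromide, C=CCBr
Why: Williamson etherification of the catechol, giving allyl ethers that tolerate organolithium, acid, peracid and fluoride and can later be removed by Pd(0) without touching benzyl ethers.

**Step 4**
Reactants: 5 3,4-bis(allyloxy)benzaldehyde
Product: 6 1,2-bis(allyloxy)-4-ethynylbenzene
Conditions: dimethyl (1-diazo-2-oxopropyl)phosphonate, K2CO3, MeOH, 0 °C to rt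
Reagents that add atoms: dimethyl (1-diazo-2-oxopropyl)phosphonate, COP(=O)(OC)C(=[N+]=[N-])C(C)=O
Why: Ohira–Bestmann (Seyferth–Gilbert) homologation, which converts non-enolisable aryl aldehydes into terminal alkynes under mild base.

**Step 5**
Reactants: 6 1,2-bis(allyloxy)-4-ethynylbenzene; 3 2,4-bis(benzyloxy)-6-(triisopropylsilyloxy)benzaldehyde
Product: 8 3-[3,4-bis(allyloxy)phenyl]-1-[2,4-bis(benzyloxy)-6-(triisopropylsilyloxy)phenyl]prop-2-yn-1-ol (racemic), via lithium arylacetylide 7 (not isolated)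
Conditions: n-BuLi, THF, −78 °C; then 3, −78 °C; AcOH quench at −78 °C; used crude
Reagents that add atoms: none
Why: 1,2-addition of a lithium acetylide to the aldehyde, in which the carbinol centre is formed racemic and erased in step 6, and the cold quench forestalls silyl migration to the new alkoxide.

**Step 6**
Reactants: 8 the propargylic alcohol
Product: 9 {3,5-bis(benzyloxy)-2-[3-(3,4-bis(allyloxy)phenyl)prop-2-yn-1-yl]phenoxy}triisopropylsilane
Conditions: Et3SiH (3 equiv), TFA (2 equiv), CH2Cl2, −40 to 0 °C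
Reagents that add atoms: none
Why: Ionic hydrogenation (SN1 deoxygenation), in which the 2,4,6-trioxygenated ring lets the propargylic cation form under mild acid and the silane delivers hydride to the benzylic carbon, giving the alkyne and not the allene.

**Step 7**
Reactants: 9 the 1,3-diarylpropyne
Product: 10 (Z)-{3,5-bis(benzyloxy)-2-[3-(3,4-bis(allyloxy)phenyl)prop-2-en-1-yl]phenoxy}triisopropylsilane
Conditions: H2 (1 atm), Lindlar catalyst, quinoline, EtOAc, rt, stopped after 1 equiv H2
Reagents that add atoms: none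
Why: Lindlar semi-hydrogenation, whose syn delivery of hydrogen gives the Z-alkene while the alkyne binds the poisoned surface far more strongly than the terminal allyl alkenes and benzyl ethers are not cleaved.

**Step 8**
Reactants: 10 the (Z)-1,3-diarylpropene
Product: 11 (2R,3S)-2-[2,4-bis(benzyloxy)-6-(triisopropylsilyloxy)benzyl]-3-[3,4-bis(allyloxy)phenyl]oxirane (cis)
Conditions: (S,S)-Jacobsen Mn(salen)Cl (5 mol %), NMO (5 equiv), mCPBA (2 equiv), CH2Cl2, −78 °C; cold aq NaOH work-up, used at once
Reagents that add atoms: 3-chloroperoxybenzoic acid, O=C(OO)c1cccc(Cl)c1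
Why: Jacobsen–Katsuki epoxidation of a cis-β-substituted styrene, in which the chiral Mn-oxo species transfers oxygen to one face of the Z-alkene and so sets both centres (benzylic S, homobenzylic R) with retention of the cis geometry, while the hypochlorite-free protocol avoids chlorination of the electron-rich A ring.

**Step 9**
Reactants: 11 the cis-epoxide
Product: 13 (S)-[3,4-bis(allyloxy)phenyl][(S)-4,6-bis(benzyloxy)-2,3-dihydrobenzofuran-2-yl]methanol (threo), via epoxy phenoxide 12 (not isolated)
Conditions: TBAF (1.5 equiv), THF, 0 °C to rt; aq NH4Cl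
Reagents that add atoms: none
Why: Fluoride desilylation followed by base-mediated 5-exo-tet epoxide opening, in which the phenoxide attacks the non-benzylic carbon with inversion (R to S) and the benzylic C–O bond is untouched (S), so the threo carbinol should result.

**Step 10**
Reactants: 13 the threo carbinol
Product: 14 4-{(S)-[(S)-4,6-bis(benzyloxy)-2,3-dihydrobenzofuran-2-yl](hydroxy)methyl}benzene-1,2-diol
Conditions: Pd(PPh3)4 (5 mol %), morpholine (6 equiv), THF, rt, degassed; used crude
Reagents that add atoms: none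
Why: Tsuji–Trost deallylation, in which Pd(0) ionises the aryl allyl ethers and morpholine captures the π-allyl fragments, freeing the catechol (aryl esters could not have been carried through the phenoxide of step 9) without touching benzyl ethers or either stereocentre.

**Step 11**
Reactants: 14 the catechol carbinol
Product: 15 dibenzyl 4-{(S)-[(S)-4,6-bis(benzyloxy)-2,3-dihydrobenzofuran-2-yl](hydroxy)methyl}-1,2-phenylene bis(carbonate)
Conditions: CbzCl (2.2 equiv), Et3N, CH2Cl2, −20 to 0 °C
Reagents that add atoms: benzyl chloroformate, O=C(Cl)OCc1ccccc1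
Why: Chemoselective O-acylation of the two phenols by a chloroformate under amine base without DMAP, which the hindered secondary alcohol should not match in rate, giving carbonates that make ring B electron-poor and are hydrogenolysable.

**Step 12**
Reactants: 15 the bis(carbonate) carbinol
Product: 16 (S)-[(S)-4,6-bis(benzyloxy)-2,3-dihydrobenzofuran-2-yl]{3,4-bis[(benzyloxycarbonyl)oxy]phenyl}methyl methanesulfonate
Conditions: Ms2O (1.5 equiv), Et3N, CH2Cl2, −20 °C; cold work-up, used crude
Reagents that add atoms: methanesulfonic anhydride, CS(=O)(=O)OS(C)(=O)=O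
Why: Sulfonylation at oxygen and hence with retention at carbon, in which the anhydride excludes chloride and the deactivated ring B together with the β-oxygen should keep the benzylic mesylate from ionising prematurely.

**Step 13**
Reactants: 16 the threo mesylate; 17 4-(benzyloxy)benzoic acid
Product: 20 (2R,3R)-5,7-bis(benzyloxy)-2-{3,4-bis[(benzyloxycarbonyl)oxy]phenyl}chroman-3-yl 4-(benzyloxy)benzoate, via zinc 4-(benzyloxy)benzoate 18 (not isolated), via cis-oxiranium ion 19 (not isolated)
Conditions: 17 (4 equiv), Et2Zn (1.5 equiv), 1,4-dioxane, rt; then 16, 70 °C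
Reagents that add atoms: none
Why: Proposed new method: the zinc centre assists departure of the mesylate while the furan oxygen attacks the benzylic carbon from the rear (3-exo-tet), giving the bridged cis-oxiranium ion 19, and a zinc-bound carboxylate then opens this ion anti at the former furan C2, so the old O–C bond breaks and the pyran ring is left by ring enlargement and not by a direct six-membered closure. The closest known reaction type is the zinc-carboxylate-mediated enlargement of α-sulfonyloxyalkyl tetrahydrofurans to 3-acyloxytetrahydropyrans, together with the rearrangement of 2-(halomethyl)-2,3-dihydrobenzofurans to 3-substituted chromans; a benzylic, aryl-ether-participated, stereospecific case is not established. Both new stereocentres are substrate-controlled: C2 arises by inversion at the mesylate carbon (S to R) and C3 by inversion at the furan carbon (S to R), so the threo precursor should give the 2,3-cis ester. The step needs a bridged and not an open cation, which the two carbonate groups on ring B and the β-oxygen should secure by destabilising the free benzylic cation, while the two benzyloxy groups keep the A-ring oxygen nucleophilic. It also needs capture at C3 and not at the benzylic carbon: a benzylic ester formed by the latter path can re-ionise through the same oxiranium ion, whereas the chroman 3-ester cannot, so material should drain to 20. The weakly basic zinc carboxylate in the presence of free acid should suppress elimination to the enol ether.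

**Step 14**
Reactants: 20 the protected chroman ester
Product: 21 (−)-epicatechin 3-O-(4-hydroxybenzoate)
Conditions: H2 (1 atm), Pd(OH)2/C, THF/MeOH, rt
Reagents that add atoms: none
Why: Hydrogenolysis cleaves the three benzyl ethers and the two benzyl carbonates (the latter with loss of CO2) under neutral conditions that should leave the secondary benzoate, the C2–O1 bond and both stereocentres untouched.

**Compound list**

1 | 2,4,6-trihydroxybenzaldehyde | O=Cc1c(O)cc(O)cc1O | starting material
2 | 2,4-bis(benzyloxy)-6-hydroxybenzaldehyde | O=Cc1c(O)cc(OCc2ccccc2)cc1OCc1ccccc1 | intermediate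
3 | 2,4-bis(benzyloxy)-6-(triisopropylsilyloxy)benzaldehyde | O=Cc1c(O[Si](C(C)C)(C(C)C)C(C)C)cc(OCc2ccccc2)cc1OCc1ccccc1 | intermediate
4 | 3,4-dihydroxybenzaldehyde | O=Cc1ccc(O)c(O)c1 | starting material
5 | 3,4-bis(allyloxy)benzaldehyde | O=Cc1ccc(OCC=C)c(OCC=C)c1 | intermediate
6 | 1,2-bis(allyloxy)-4-ethynylbenzene | C#Cc1ccc(OCC=C)c(OCC=C)c1 | intermediate
7 | lithium [3,4-bis(allyloxy)phenyl]acetylide (not isolated) | [Li]C#Cc1ccc(OCC=C)c(OCC=C)c1 | intermediate
8 | 3-[3,4-bis(allyloxy)phenyl]-1-[2,4-bis(benzyloxy)-6-(triisopropylsilyloxy)phenyl]prop-2-yn-1-ol (racemic) | OC(C#Cc1ccc(OCC=C)c(OCC=C)c1)c1c(O[Si](C(C)C)(C(C)C)C(C)C)cc(OCc2ccccc2)cc1OCc1ccccc1 | intermediate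
9 | {3,5-bis(benzyloxy)-2-[3-(3,4-bis(allyloxy)phenyl)prop-2-yn-1-yl]phenoxy}triisopropylsilane | C(C#Cc1ccc(OCC=C)c(OCC=C)c1)c1c(O[Si](C(C)C)(C(C)C)C(C)C)cc(OCc2ccccc2)cc1OCc1ccccc1 | intermediate
10 | (Z)-{3,5-bis(benzyloxy)-2-[3-(3,4-bis(allyloxy)phenyl)prop-2-en-1-yl]phenoxy}triisopropylsilane | C(/C=C\c1ccc(OCC=C)c(OCC=C)c1)c1c(O[Si](C(C)C)(C(C)C)C(C)C)cc(OCc2ccccc2)cc1OCc1ccccc1 | intermediate
11 | (2R,3S)-2-[2,4-bis(benzyloxy)-6-(triisopropylsilyloxy)benzyl]-3-[3,4-bis(allyloxy)phenyl]oxirane (cis) | C([C@H]1O[C@H]1c1ccc(OCC=C)c(OCC=C)c1)c1c(O[Si](C(C)C)(C(C)C)C(C)C)cc(OCc2ccccc2)cc1OCc1ccccc1 | intermediate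
12 | tetrabutylammonium 3,5-bis(benzyloxy)-2-{[(2R,3S)-3-(3,4-bis(allyloxy)phenyl)oxiran-2-yl]methyl}phenolate (not isolated) | C([C@H]1O[C@H]1c1ccc(OCC=C)c(OCC=C)c1)c1c([O-])cc(OCc2ccccc2)cc1OCc1ccccc1.CCCC[N+](CCCC)(CCCC)CCCC | intermediate
13 | (S)-[3,4-bis(allyloxy)phenyl][(S)-4,6-bis(benzyloxy)-2,3-dihydrobenzofuran-2-yl]methanol (threo) | O[C@@H](c1ccc(OCC=C)c(OCC=C)c1)[C@@H]1Cc2c(OCc3ccccc3)cc(OCc3ccccc3)cc2O1 | intermediate
14 | 4-{(S)-[(S)-4,6-bis(benzyloxy)-2,3-dihydrobenzofuran-2-yl](hydroxy)methyl}benzene-1,2-diol | O[C@@H](c1ccc(O)c(O)c1)[C@@H]1Cc2c(OCc3ccccc3)cc(OCc3ccccc3)cc2O1 | intermediate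
15 | dibenzyl 4-{(S)-[(S)-4,6-bis(benzyloxy)-2,3-dihydrobenzofuran-2-yl](hydroxy)methyl}-1,2-phenylene bis(carbonate) | O[C@@H](c1ccc(OC(=O)OCc2ccccc2)c(OC(=O)OCc2ccccc2)c1)[C@@H]1Cc2c(OCc3ccccc3)cc(OCc3ccccc3)cc2O1 | intermediate
16 | (S)-[(S)-4,6-bis(benzyloxy)-2,3-dihydrobenzofuran-2-yl]{3,4-bis[(benzyloxycarbonyl)oxy]phenyl}methyl methanesulfonate (threo) | CS(=O)(=O)O[C@@H](c1ccc(OC(=O)OCc2ccccc2)c(OC(=O)OCc2ccccc2)c1)[C@@H]1Cc2c(OCc3ccccc3)cc(OCc3ccccc3)cc2O1 | intermediate
17 | 4-(benzyloxy)benzoic acid | O=C(O)c1ccc(OCc2ccccc2)cc1 | starting material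
18 | zinc bis[4-(benzyloxy)benzoate] (not isolated) | [Zn+2].[O-]C(=O)c1ccc(OCc2ccccc2)cc1.[O-]C(=O)c1ccc(OCc2ccccc2)cc1 | intermediate
19 | bridged cis-oxiranium cation in which the former furan oxygen is bonded to C7a, the former furan C2 and the benzylic carbon, aryl and CH2 cis (not isolated) | O=C(OCc1ccccc1)Oc1ccc([C@@H]2[C@@H]3Cc4c(OCc5ccccc5)cc(OCc5ccccc5)cc4[O+]23)cc1OC(=O)OCc1ccccc1 | intermediate
20 | (2R,3R)-5,7-bis(benzyloxy)-2-{3,4-bis[(benzyloxycarbonyl)oxy]phenyl}chroman-3-yl 4-(benzyloxy)benzoate | O=C(O[C@@H]1Cc2c(OCc3ccccc3)cc(OCc3ccccc3)cc2O[C@@H]1c1ccc(OC(=O)OCc2ccccc2)c(OC(=O)OCc2ccccc2)c1)c1ccc(OCc2ccccc2)cc1 | intermediate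
21 | (−)-epicatechin 3-O-(4-hydroxybenzoate), (2R,3R) | O=C(O[C@@H]1Cc2c(O)cc(O)cc2O[C@@H]1c1ccc(O)c(O)c1)c1ccc(O)cc1 | target

**Totals**

Total step count: 14. Longest linear sequence: 12 steps (1 → 21 through steps 1, 2, 5–14; the branch from 4 through steps 3–14 is equally long).

**Steps most likely to fail**

1. Step 13 (Proposed new method). Ionisation may escape the bridged pathway and pass through an open benzylic cation, eroding configuration at C2; the intermediate may lose a proton to an enol ether; or the sulfonate may return at C3. The fallback uses known chemistry, sets out from 10 and rejoins at 21. Radical Z-to-E isomerisation of 10 (cat. PhSSPh, hν) should give the (E)-alkene F1. Shi epoxidation with the L-fructose-derived (ent) ketone and Oxone should give the (2S,3S)-trans-epoxide F2. Acetic-acid-buffered TBAF should free the epoxy phenol F3, which under catalytic camphorsulfonic acid should close 6-endo at the activated benzylic carbon with inversion to the 2,3-trans flavan-3-ol F4. Dess–Martin oxidation should give the flavan-3-one F5, and L-Selectride reduction from the face opposite the C2 aryl group should give the 2,3-cis flavan-3-ol F6. Steglich esterification with 17 (EDC, DMAP) should give the 3-O-[4-(benzyloxy)benzoate] F7, Pd(0)/morpholine deallylation the catechol ester F8, and hydrogenolysis (H2, Pd/C) the target 21.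

2. Step 8. Oxygen transfer may proceed stepwise and leak to the trans-epoxide, facial selectivity may be incomplete, and the electron-rich epoxide may open during work-up. The fallback sets out from 10 and rejoins at 13. The (E)-alkene F1 (made from 10 as above) is epoxidised under Shi conditions with the D-fructose-derived ketone, which is reliable for trans-β-substituted styrenes and should give the (2R,3R)-trans-epoxide F9. TBAF should then give, by the same 5-exo opening, the erythro carbinol F10. Dess–Martin oxidation should give the α-aryloxy ketone F11, and L-Selectride reduction under Felkin–Anh (non-chelation) control should deliver the threo carbinol 13.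

3. Step 1. The partial alkylation may not stop cleanly, through over-benzylation of the chelated hydroxyl and C-benzylation of the phloroglucinol ring. The fallback sets out from 1 and rejoins at 2. Exhaustive benzylation (BnBr in excess, K2CO3, DMF, 60 °C) should give 2,4,6-tris(benzyloxy)benzaldehyde F12, from which MgBr2·OEt2 (toluene/Et2O, reflux) should remove one ortho benzyl group by chelation to the formyl oxygen, giving 2.

**Further compounds**

F1 | step 13 | (E)-{3,5-bis(benzyloxy)-2-[3-(3,4-bis(allyloxy)phenyl)prop-2-en-1-yl]phenoxy}triisopropylsilane | C(/C=C/c1ccc(OCC=C)c(OCC=C)c1)c1c(O[Si](C(C)C)(C(C)C)C(C)C)cc(OCc2ccccc2)cc1OCc1ccccc1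
F2 | step 13 | (2S,3S)-2-[2,4-bis(benzyloxy)-6-(triisopropylsilyloxy)benzyl]-3-[3,4-bis(allyloxy)phenyl]oxirane (trans) | C([C@@H]1O[C@H]1c1ccc(OCC=C)c(OCC=C)c1)c1c(O[Si](C(C)C)(C(C)C)C(C)C)cc(OCc2ccccc2)cc1OCc1ccccc1
F3 | step 13 | 3,5-bis(benzyloxy)-2-{[(2S,3S)-3-(3,4-bis(allyloxy)phenyl)oxiran-2-yl]methyl}phenol | C([C@@H]1O[C@H]1c1ccc(OCC=C)c(OCC=C)c1)c1c(O)cc(OCc2ccccc2)cc1OCc1ccccc1
F4 | step 13 | (2R,3S)-2-[3,4-bis(allyloxy)phenyl]-5,7-bis(benzyloxy)chroman-3-ol | O[C@H]1Cc2c(OCc3ccccc3)cc(OCc3ccccc3)cc2O[C@@H]1c1ccc(OCC=C)c(OCC=C)c1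
F5 | step 13 | (2R)-2-[3,4-bis(allyloxy)phenyl]-5,7-bis(benzyloxy)chroman-3-one | O=C1Cc2c(OCc3ccccc3)cc(OCc3ccccc3)cc2O[C@@H]1c1ccc(OCC=C)c(OCC=C)c1
F6 | step 13 | (2R,3R)-2-[3,4-bis(allyloxy)phenyl]-5,7-bis(benzyloxy)chroman-3-ol | O[C@@H]1Cc2c(OCc3ccccc3)cc(OCc3ccccc3)cc2O[C@@H]1c1ccc(OCC=C)c(OCC=C)c1
F7 | step 13 | (2R,3R)-2-[3,4-bis(allyloxy)phenyl]-5,7-bis(benzyloxy)chroman-3-yl 4-(benzyloxy)benzoate | O=C(O[C@@H]1Cc2c(OCc3ccccc3)cc(OCc3ccccc3)cc2O[C@@H]1c1ccc(OCC=C)c(OCC=C)c1)c1ccc(OCc2ccccc2)cc1
F8 | step 13 | (2R,3R)-5,7-bis(benzyloxy)-2-(3,4-dihydroxyphenyl)chroman-3-yl 4-(benzyloxy)benzoate | O=C(O[C@@H]1Cc2c(OCc3ccccc3)cc(OCc3ccccc3)cc2O[C@@H]1c1ccc(O)c(O)c1)c1ccc(OCc2ccccc2)cc1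
F9 | step 8 | (2R,3R)-2-[2,4-bis(benzyloxy)-6-(triisopropylsilyloxy)benzyl]-3-[3,4-bis(allyloxy)phenyl]oxirane (trans) | C([C@H]1O[C@@H]1c1ccc(OCC=C)c(OCC=C)c1)c1c(O[Si](C(C)C)(C(C)C)C(C)C)cc(OCc2ccccc2)cc1OCc1ccccc1
F10 | step 8 | (R)-[3,4-bis(allyloxy)phenyl][(S)-4,6-bis(benzyloxy)-2,3-dihydrobenzofuran-2-yl]methanol (erythro) | O[C@H](c1ccc(OCC=C)c(OCC=C)c1)[C@@H]1Cc2c(OCc3ccccc3)cc(OCc3ccccc3)cc2O1
F11 | step 8 | [3,4-bis(allyloxy)phenyl][(S)-4,6-bis(benzyloxy)-2,3-dihydrobenzofuran-2-yl]methanone | O=C(c1ccc(OCC=C)c(OCC=C)c1)[C@@H]1Cc2c(OCc3ccccc3)cc(OCc3ccccc3)cc2O1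
F12 | step 1 | 2,4,6-tris(benzyloxy)benzaldehyde | O=Cc1c(OCc2ccccc2)cc(OCc2ccccc2)cc1OCc1ccccc1
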